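Ring A of the coumarin (C4a, C5, C6, C7, C8, C8a) is a resorcinol in which the chain-bearing C8 sits between the oxygens on C7 and C8a, and the route exploits exactly this pattern. Ring A is built around the finished chiral chain: heating cyclobut-2-enone with a triisopropylsilyl ynol ether that carries C1′ and C2′ as a cis-acetonide (from D-erythronolactone) forms C8–C8a and C6–C7 and closes the benzene ring in one operation, giving a phenol whose only free ortho carbon is C4a. Formylation there, ylide lactonisation, silyl-to-methyl exchange at O7, acetonide hydrolysis and acylation of O2′ finish the synthesis.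

Key step: step 8

Remark: (1′R,2′S) is the erythro diol, so it maps onto a cis-4,5-disubstituted dioxolane and onto (3aR,6aR)-erythronolactone acetonide, whose carbonyl carbon becomes C3′ and whose CH2 carbon becomes C8; the side chain is numbered C1′ (on C8) to C4′ throughout.

Step 1
Reactants: 1 2,3-O-isopropylidene-D-erythronolactone
Product: 2 (3aR,6aR)-2,2,4-trimethyltetrahydro-4H-furo[3,4-d][1,3]dioxol-4-ol (anomeric mixture)
Conditions: MeLi (1.05 equiv), THF, −78 °C; AcOH quench at −78 °C
Reagents that add atoms: methyllithium, [Li]C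
Why: Nucleophilic addition of one equivalent of methyllithium to the γ-lactone stops at the tetrahedral lithium alkoxide at −78 °C, and a cold quench releases the methyl ketone as its cyclic hemiketal with both dioxolane stereocentres untouched.

Step 2
Reactants: 2 (3aR,6aR)-2,2,4-trimethyltetrahydro-4H-furo[3,4-d][1,3]dioxol-4-ol
Product: 4 [(4R,5S)-2,2-dimethyl-5-(prop-1-en-2-yl)-1,3-dioxolan-4-yl]methanol, via open-chain hydroxy ketone 3 (not isolated)
Conditions: Ph3PCH3Br, KOtBu, THF, 0 °C → reflux
Reagents that add atoms: methyltriphenylphosphonium bromide, C[P+](c1ccccc1)(c1ccccc1)c1ccccc1.[Br-]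
Why: Under base the lactol is in equilibrium with hydroxy ketone 3, whose ketone the non-stabilised ylide converts into the 1,1-disubstituted alkene (Wittig methylenation), while the cis-dioxolane carries C1′ and C2′ unchanged as long as a large excess of ylide is avoided, which limits enolisation next to the ketone.

Step 3
Reactants: 4 [(4R,5S)-2,2-dimethyl-5-(prop-1-en-2-yl)-1,3-dioxolan-4-yl]methanol
Product: 5 (4S,5S)-2,2-dimethyl-5-(prop-1-en-2-yl)-1,3-dioxolane-4-carbaldehyde
Conditions: TEMPO (cat.), PhI(OAc)2, CH2Cl2, rt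
Reagents that add atoms: none
Why: Oxoammonium (TEMPO) oxidation with PhI(OAc)2 as terminal oxidant stops at the aldehyde and uses no amine base, so the epimerisable cis-dioxolane aldehyde should keep its configuration and the alkene is not attacked.

Step 4
Reactants: 5 (4S,5S)-2,2-dimethyl-5-(prop-1-en-2-yl)-1,3-dioxolane-4-carbaldehyde
Product: 6 (4R,5S)-4-(2,2-dibromoethenyl)-2,2-dimethyl-5-(prop-1-en-2-yl)-1,3-dioxolane
Conditions: CBr4, PPh3, Zn dust, CH2Cl2, rt (ylide pre-formed); then 5, 0 °C → rt
Reagents that add atoms: carbon tetrabromide, BrC(Br)(Br)Br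
Why: Corey–Fuchs dibromo-olefination with the ylide pre-formed from CBr4, PPh3 and zinc is a Wittig reaction under essentially neutral conditions, which avoids the carbonate/methanol medium of diazophosphonate homologations that could epimerise the cis aldehyde.

Step 5
Reactants: 6 (4R,5S)-4-(2,2-dibromoethenyl)-2,2-dimethyl-5-(prop-1-en-2-yl)-1,3-dioxolane; 7 triisopropylsilyl trifluoromethanesulfonate
Product: 10 ({[(4R,5S)-2,2-dimethyl-5-(prop-1-en-2-yl)-1,3-dioxolan-4-yl]ethynyl}oxy)triisopropylsilane, via lithium acetylide 8 (not isolated), via lithium ynolate 9 (not isolated)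
Conditions: n-BuLi (2.05 equiv), THF, −78 °C; LiOOtBu (from tBuOOH and LiN(SiMe3)2), −78 → 0 °C; 7, −78 °C
Reagents that add atoms: tert-butyl hydroperoxide, CC(C)(C)OO; triisopropylsilyl trifluoromethanesulfonate 7, CC(C)[Si](OS(=O)(=O)C(F)(F)F)(C(C)C)C(C)C
Why: Bromine–lithium exchange, Fritsch–Buttenberg–Wiechell rearrangement and deprotonation (second stage of the Corey–Fuchs sequence) give acetylide 8 without isolating the volatile terminal alkyne, the electrophilic oxygen of LiOOtBu converts 8 into ynolate 9 (oxenoid oxidation of an acetylide), and the hard silyl triflate traps 9 on oxygen.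

Step 6
Reactants: 11 3-oxocyclobutane-1-carboxylic acid
Product: 12 3-bromocyclobutan-1-one
Conditions: HgO, Br2, MgSO4, CH2Cl2, reflux
Reagents that add atoms: bromine, BrBr
Why: Cristol–Firth variant of the Hunsdiecker bromodecarboxylation, in which the acyl hypobromite formed from the acid, HgO and Br2 fragments to CO2 and a cyclobutyl radical that abstracts bromine, the ketone being inert.

Step 7
Reactants: 12 3-bromocyclobutan-1-one
Product: 13 cyclobut-2-en-1-one
Conditions: n-Bu3N, rt, reduced pressure, distilled into a −78 °C trap; kept cold in toluene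
Reagents that add atoms: none
Why: Amine-induced 1,2-elimination of HBr from the β-bromo ketone (E1cB) gives the strained enone, which is distilled out as it forms and stored cold in solution to prevent polymerisation.

Step 8
Reactants: 10 ({[(4R,5S)-2,2-dimethyl-5-(prop-1-en-2-yl)-1,3-dioxolan-4-yl]ethynyl}oxy)triisopropylsilane; 13 cyclobut-2-en-1-one
Product: 18 2-[(4R,5S)-2,2-dimethyl-5-(prop-1-en-2-yl)-1,3-dioxolan-4-yl]-3-[(triisopropylsilyl)oxy]phenol, via vinylketene 14 (not isolated), via vinylcyclobutenone adduct 15 (not isolated), via dienylketene 16 (not isolated), via cyclohexadienone 17 (not isolated)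
Conditions: 13 (2 equiv, added slowly), toluene, 80 °C → 110 °C
Reagents that add atoms: none
Why: Danheiser benzannulation, the closest known reaction type being the thermal union of cyclobutenones with silyl ynol ethers: four-electron electrocyclic opening of 13 gives vinylketene 14, whose carbonyl carbon is attacked by the chain-bearing, nucleophilic carbon of ynol ether 10 in a ketene–alkyne (2+2) cycloaddition to give 15, creating C8–C8a and C6–C7. Cyclobutenone 15 opens (four electrons) to dienylketene 16, which closes ring A by a thermal disrotatory six-electron electrocyclisation that re-forms the C4a–C8a bond, and dienone 17 tautomerises to phenol 18. No stereocentre is formed in 18 (the vinyl-bearing carbon of 15 becomes planar again), and C1′ and C2′ are carried unchanged inside the cis-dioxolane, which has no acidic or ionisable position under neutral thermal conditions. The selectivity required is regiochemical and is secured by the polarisation of the ynol ether, so that the chain ends on C8 between the new hydroxyl (C8a) and the silyloxy group (C7). The triisopropylsilyl group is kept because silyl ynol ethers, unlike ethyl or tert-butyl ynol ethers, cannot fragment to ketenes by a retro-ene path at this temperature, and slow addition of 13 to hot 10 keeps the ketene concentration low so that it is captured by 10 and not by 13 or by phenol 18.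

Step 9
Reactants: 18 2-[(4R,5S)-2,2-dimethyl-5-(prop-1-en-2-yl)-1,3-dioxolan-4-yl]-3-[(triisopropylsilyl)oxy]phenol
Product: 19 2-hydroxy-3-[(4R,5S)-2,2-dimethyl-5-(prop-1-en-2-yl)-1,3-dioxolan-4-yl]-4-[(triisopropylsilyl)oxy]benzaldehyde
Conditions: MgCl2, Et3N, (CH2O)n, MeCN, reflux
Reagents that add atoms: paraformaldehyde (as formaldehyde), C=O
Why: Casnati–Skattebøl ortho-formylation, in which the magnesium phenoxide directs formaldehyde to the only free ortho carbon (C4a, also para to the silyloxy group) and a second formaldehyde oxidises the benzylic alkoxide to the aldehyde, the basic medium leaving acetonide, silyl ether and alkene alone.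

Step 10
Reactants: 19 2-hydroxy-3-[(4R,5S)-2,2-dimethyl-5-(prop-1-en-2-yl)-1,3-dioxolan-4-yl]-4-[(triisopropylsilyl)oxy]benzaldehyde
Product: 21 8-[(4R,5S)-2,2-dimethyl-5-(prop-1-en-2-yl)-1,3-dioxolan-4-yl]-7-[(triisopropylsilyl)oxy]-2H-chromen-2-one, via phosphoranylidene ester 20 (not isolated)
Conditions: Ph3P=C=C=O, toluene, reflux
Reagents that add atoms: (triphenylphosphoranylidene)ketene, O=C=C=P(c1ccccc1)(c1ccccc1)c1ccccc1
Why: The phenol adds across the ketene C=C of Ph3P=C=C=O to give ester ylide 20, whose intramolecular Wittig reaction with the ortho aldehyde can only deliver the cis alkene within the six-membered lactone, so the pyranone ring should close at 110 °C without the hot E-to-Z isomerisation that an intermolecular Wittig route needs.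

Step 11
Reactants: 21 8-[(4R,5S)-2,2-dimethyl-5-(prop-1-en-2-yl)-1,3-dioxolan-4-yl]-7-[(triisopropylsilyl)oxy]-2H-chromen-2-one
Product: 23 8-[(4R,5S)-2,2-dimethyl-5-(prop-1-en-2-yl)-1,3-dioxolan-4-yl]-7-methoxy-2H-chromen-2-one, via caesium phenoxide 22 (not isolated)
Conditions: CsF, MeI, DMF, rt → 40 °C
Reagents that add atoms: iodomethane, CI
Why: Fluoride removes the aryl silyl group (the 2-oxochromen-7-olate is a good leaving group from silicon) and the naked phenoxide 22 is O-methylated in the same flask (Williamson etherification), under conditions to which the acetonide and the lactone are inert.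

Step 12
Reactants: 23 8-[(4R,5S)-2,2-dimethyl-5-(prop-1-en-2-yl)-1,3-dioxolan-4-yl]-7-methoxy-2H-chromen-2-one
Product: 24 8-[(1R,2S)-1,2-dihydroxy-3-methylbut-3-en-1-yl]-7-methoxy-2H-chromen-2-one
Conditions: AcOH/H2O (4:1), 50 °C
Reagents that add atoms: none
Why: Specific-acid hydrolysis of the isopropylidene ketal cleaves only the bonds to the ketal carbon, so both carbinol C–O bonds and their configurations are kept, and dilute acetic acid is too weak to ionise the benzylic C1′–O bond or to hydrate the alkene.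

Step 13
Reactants: 24 8-[(1R,2S)-1,2-dihydroxy-3-methylbut-3-en-1-yl]-7-methoxy-2H-chromen-2-one; 25 3-methylbutanoyl chloride
Product: 26 (1R,2S)-1-hydroxy-1-(7-methoxy-2-oxo-2H-chromen-8-yl)-3-methylbut-3-en-2-yl 3-methylbutanoate
Conditions: 25 (1.05 equiv), pyridine, CH2Cl2, −20 °C
Reagents that add atoms: 3-methylbutanoyl chloride 25, CC(C)CC(Cl)=O
Why: Kinetic esterification with one equivalent of the acid chloride and pyridine at low temperature should select the allylic O2′ hydroxyl, since the benzylic O1′ hydroxyl is flanked by both ortho substituents of ring A (the C7 methoxy group and the C8a ring oxygen), and the absence of stronger base or acyl-transfer catalyst disfavours 1,2-acyl migration.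

Compound list
1 | 2,3-O-isopropylidene-D-erythronolactone, (3aR,6aR)-2,2-dimethyldihydrofuro[3,4-d][1,3]dioxol-4(3aH)-one | O=C1[C@@H]2OC(C)(C)O[C@@H]2CO1 | starting material
2 | (3aR,6aR)-2,2,4-trimethyltetrahydro-4H-furo[3,4-d][1,3]dioxol-4-ol (anomeric mixture) | OC1(C)[C@@H]2OC(C)(C)O[C@@H]2CO1 | intermediate
3 | 1-[(4R,5R)-5-(hydroxymethyl)-2,2-dimethyl-1,3-dioxolan-4-yl]ethan-1-one (open-chain form of 2) | CC(=O)[C@@H]1OC(C)(C)O[C@@H]1CO | intermediate
4 | [(4R,5S)-2,2-dimethyl-5-(prop-1-en-2-yl)-1,3-dioxolan-4-yl]methanol | C=C(C)[C@@H]1OC(C)(C)O[C@@H]1CO | intermediate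
5 | (4S,5S)-2,2-dimethyl-5-(prop-1-en-2-yl)-1,3-dioxolane-4-carbaldehyde | C=C(C)[C@@H]1OC(C)(C)O[C@@H]1C=O | intermediate
6 | (4R,5S)-4-(2,2-dibromoethenyl)-2,2-dimethyl-5-(prop-1-en-2-yl)-1,3-dioxolane | C=C(C)[C@@H]1OC(C)(C)O[C@@H]1C=C(Br)Br | intermediate
7 | triisopropylsilyl trifluoromethanesulfonate | CC(C)[Si](OS(=O)(=O)C(F)(F)F)(C(C)C)C(C)C | starting material
8 | lithium [(4R,5S)-2,2-dimethyl-5-(prop-1-en-2-yl)-1,3-dioxolan-4-yl]acetylide | C=C(C)[C@@H]1OC(C)(C)O[C@@H]1C#C[Li] | intermediate
9 | lithium 2-[(4R,5S)-2,2-dimethyl-5-(prop-1-en-2-yl)-1,3-dioxolan-4-yl]ethyn-1-olate | C=C(C)[C@@H]1OC(C)(C)O[C@@H]1C#CO[Li] | intermediate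
10 | ({[(4R,5S)-2,2-dimethyl-5-(prop-1-en-2-yl)-1,3-dioxolan-4-yl]ethynyl}oxy)triisopropylsilane | C=C(C)[C@@H]1OC(C)(C)O[C@@H]1C#CO[Si](C(C)C)(C(C)C)C(C)C | intermediate
11 | 3-oxocyclobutane-1-carboxylic acid | O=C1CC(C1)C(=O)O | starting material
12 | 3-bromocyclobutan-1-one | O=C1CC(Br)C1 | intermediate
13 | cyclobut-2-en-1-one | O=C1CC=C1 | intermediate
14 | buta-1,3-dien-1-one (vinylketene) | C=CC=C=O | intermediate
15 | 4-ethenyl-2-[(4R,5S)-2,2-dimethyl-5-(prop-1-en-2-yl)-1,3-dioxolan-4-yl]-3-[(triisopropylsilyl)oxy]cyclobut-2-en-1-one (both epimers at C4) | C=C(C)[C@@H]1OC(C)(C)O[C@@H]1C1=C(O[Si](C(C)C)(C(C)C)C(C)C)C(C=C)C1=O | intermediate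
16 | 2-[(4R,5S)-2,2-dimethyl-5-(prop-1-en-2-yl)-1,3-dioxolan-4-yl]-3-[(triisopropylsilyl)oxy]hexa-1,3,5-trien-1-one | C=C(C)[C@@H]1OC(C)(C)O[C@@H]1C(=C=O)C(O[Si](C(C)C)(C(C)C)C(C)C)=CC=C | intermediate
17 | 2-[(4R,5S)-2,2-dimethyl-5-(prop-1-en-2-yl)-1,3-dioxolan-4-yl]-3-[(triisopropylsilyl)oxy]cyclohexa-2,4-dien-1-one | C=C(C)[C@@H]1OC(C)(C)O[C@@H]1C1=C(O[Si](C(C)C)(C(C)C)C(C)C)C=CCC1=O | intermediate
18 | 2-[(4R,5S)-2,2-dimethyl-5-(prop-1-en-2-yl)-1,3-dioxolan-4-yl]-3-[(triisopropylsilyl)oxy]phenol | C=C(C)[C@@H]1OC(C)(C)O[C@@H]1c1c(O)cccc1O[Si](C(C)C)(C(C)C)C(C)C | intermediate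
19 | 2-hydroxy-3-[(4R,5S)-2,2-dimethyl-5-(prop-1-en-2-yl)-1,3-dioxolan-4-yl]-4-[(triisopropylsilyl)oxy]benzaldehyde | C=C(C)[C@@H]1OC(C)(C)O[C@@H]1c1c(O)c(C=O)ccc1O[Si](C(C)C)(C(C)C)C(C)C | intermediate
20 | 2-formyl-6-[(4R,5S)-2,2-dimethyl-5-(prop-1-en-2-yl)-1,3-dioxolan-4-yl]-5-[(triisopropylsilyl)oxy]phenyl (triphenylphosphoranylidene)acetate | C=C(C)[C@@H]1OC(C)(C)O[C@@H]1c1c(OC(=O)C=P(c2ccccc2)(c2ccccc2)c2ccccc2)c(C=O)ccc1O[Si](C(C)C)(C(C)C)C(C)C | intermediate
21 | 8-[(4R,5S)-2,2-dimethyl-5-(prop-1-en-2-yl)-1,3-dioxolan-4-yl]-7-[(triisopropylsilyl)oxy]-2H-chromen-2-one | C=C(C)[C@@H]1OC(C)(C)O[C@@H]1c1c(O[Si](C(C)C)(C(C)C)C(C)C)ccc2ccc(=O)oc12 | intermediate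
22 | caesium 8-[(4R,5S)-2,2-dimethyl-5-(prop-1-en-2-yl)-1,3-dioxolan-4-yl]-2-oxo-2H-chromen-7-olate | C=C(C)[C@@H]1OC(C)(C)O[C@@H]1c1c([O-])ccc2ccc(=O)oc12.[Cs+] | intermediate
23 | 8-[(4R,5S)-2,2-dimethyl-5-(prop-1-en-2-yl)-1,3-dioxolan-4-yl]-7-methoxy-2H-chromen-2-one | C=C(C)[C@@H]1OC(C)(C)O[C@@H]1c1c(OC)ccc2ccc(=O)oc12 | intermediate
24 | 8-[(1R,2S)-1,2-dihydroxy-3-methylbut-3-en-1-yl]-7-methoxy-2H-chromen-2-one | C=C(C)[C@H](O)[C@H](O)c1c(OC)ccc2ccc(=O)oc12 | intermediate
25 | 3-methylbutanoyl chloride | CC(C)CC(Cl)=O | starting material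
26 | (1R,2S)-1-hydroxy-1-(7-methoxy-2-oxo-2H-chromen-8-yl)-3-methylbut-3-en-2-yl 3-methylbutanoate | C=C(C)[C@H](OC(=O)CC(C)C)[C@H](O)c1c(OC)ccc2ccc(=O)oc12 | target

Total step count: 13. Longest linear sequence: 11 steps (steps 1–5, then 8–13); steps 6 and 7 are the two-step branch to cyclobutenone 13.

Steps most likely to fail

Step 8. The parent enone 13 may polymerise, or the ketene derived from it may be consumed by 13 or by the product phenol faster than the hindered ynol ether 10 captures it. The fallback sets out from 10 and returns to the route at phenol 18 through the same intermediates 14 to 17, but generates the vinylketene at room temperature by photochemical Wolff rearrangement instead of thermal ring opening. But-3-en-2-one would be trifluoroacetylated at its kinetic enolate (LiN(SiMe3)2, CF3CO2CH2CF3, THF, −78 °C) to 1,1,1-trifluorohex-5-ene-2,4-dione F1. Deacylative diazo transfer (MsN3, Et3N, H2O, MeCN) would then give 1-diazobut-3-en-2-one F2, to be used at once in solution. Irradiation of F2 with 10 (254 nm, 1,2-dichloroethane, rt, then 80 °C to complete the cascade) should give 18.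

Step 13. Discrimination between O1′ and O2′ may be insufficient, double acylation may occur, or the acyl group may migrate from O2′ to O1′ during reaction or work-up. The fallback sets out from diol 24 and returns at target 26, replacing competition between two free hydroxyls by covalent activation of one oxygen. Diol 24 would be heated with Bu2SnO (toluene, reflux, removal of water) to give the stannylene acetal 8-[(4R,5S)-2,2-dibutyl-5-(prop-1-en-2-yl)-1,3,2-dioxastannolan-4-yl]-7-methoxy-2H-chromen-2-one F3. F3 would then be treated with 25 alone (CH2Cl2, 0 °C, no base). Stannylene acetals accept a single acyl group at the more accessible oxygen under neutral conditions that do not promote acyl migration, and aqueous work-up frees O1′.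

Step 5. Oxygen transfer from the peroxide to the acetylide may be incomplete (leaving the terminal alkyne after work-up), or the ynol ether may be lost by C-silylation or by hydrolysis during isolation. The fallback sets out from aldehyde 5 and returns at ynolate 9, hence at 10, making the ynolate by rearrangement instead of oxidation (Kowalski ester homologation). Pinnick oxidation of 5 (NaClO2, NaH2PO4, 2-methylbut-2-ene, tBuOH/H2O) would give (4S,5S)-2,2-dimethyl-5-(prop-1-en-2-yl)-1,3-dioxolane-4-carboxylic acid F4, and Me3SiCHN2 (MeOH/toluene) its methyl ester, methyl (4S,5S)-2,2-dimethyl-5-(prop-1-en-2-yl)-1,3-dioxolane-4-carboxylate F5. Addition of LiCHBr2 (from CH2Br2 and lithium 2,2,6,6-tetramethylpiperidide, THF, −78 °C) followed by LiN(SiMe3)2 would give lithium 2,2-dibromo-1-[(4S,5S)-2,2-dimethyl-5-(prop-1-en-2-yl)-1,3-dioxolan-4-yl]ethen-1-olate F6. With n-BuLi (−78 → 0 °C) F6 should rearrange with retention at the migrating carbon to ynolate 9, which is silylated with 7 as in step 5.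

Further compounds
F1 | step 8 | 1,1,1-trifluorohex-5-ene-2,4-dione | C=CC(=O)CC(=O)C(F)(F)F
F2 | step 8 | 1-diazobut-3-en-2-one | C=CC(=O)C=[N+]=[N-]
F3 | step 13 | 8-[(4R,5S)-2,2-dibutyl-5-(prop-1-en-2-yl)-1,3,2-dioxastannolan-4-yl]-7-methoxy-2H-chromen-2-one | C=C(C)[C@@H]1O[Sn](CCCC)(CCCC)O[C@@H]1c1c(OC)ccc2ccc(=O)oc12
F4 | step 5 | (4S,5S)-2,2-dimethyl-5-(prop-1-en-2-yl)-1,3-dioxolane-4-carboxylic acid | C=C(C)[C@@H]1OC(C)(C)O[C@@H]1C(=O)O
F5 | step 5 | methyl (4S,5S)-2,2-dimethyl-5-(prop-1-en-2-yl)-1,3-dioxolane-4-carboxylate | C=C(C)[C@@H]1OC(C)(C)O[C@@H]1C(=O)OC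
F6 | step 5 | lithium 2,2-dibromo-1-[(4S,5S)-2,2-dimethyl-5-(prop-1-en-2-yl)-1,3-dioxolan-4-yl]ethen-1-olate | C=C(C)[C@@H]1OC(C)(C)O[C@@H]1C(O[Li])=C(Br)Br
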